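## The problem

Podocarpusflavone A (24) is a biflavone in which C3' of a 5,7,4'-trihydroxyflavone (unit 1) is bonded to C8 of a 5,7-dihydroxy-4'-methoxyflavone (unit 2). It has no stereocentre. The only stereo element is the C3'–C8 axis, which the structure leaves undefined, so there is nothing to control and nothing that could exert control. The difficulty is constitutional: the inter-unit bond joins two aromatic carbons, is flanked by three oxygens (O4' of unit 1, O7 and O1 of unit 2), and must sit at C8 rather than at the electronically similar C6 of unit 2. Five phenols have to be told apart from one methyl ether, so the methyl ether should arrive with its own building block and all phenols should share one protecting group that leaves without touching it. Several groups are fragile: phloroglucinol rings oxidise in base, polyketo esters lactonise or fragment, both pyranone rings open in hot hydroxide, and a 5-hydroxyflavone with a C8 substituent can isomerise to the C6 series in hot strong acid (Wessely–Moser rearrangement). The enabling feature is ring A of unit 2: C5, C7 and C8a carry oxygen, and C8 carries ring B of unit 1 between O7 and O1. Such a 2-arylphloroglucinol is the folded form of a 6-aryl-3,5-dioxohexanoate, so the hindered aryl–aryl bond can be prepared as an ordinary benzylic C–C bond of an open chain and ring A closed around it.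

## Retrosynthesis

**24 from 23.** Five O–benzyl bonds are cut. Benzyl is the single phenol protecting group because hydrogenolysis is neutral, leaves the anisyl methyl ether alone and avoids the acid that could move the aryl group from C8 to C6. The forward step must remove five benzyl groups without reducing either C2=C3 bond.

**23 from 17 and 19.** Ring C of unit 1 is opened at O1–C2, giving the 1,3-diketone 22, and then at C2–C3, giving flavone acid 17 (via its acid chloride 20) and the acetophenone 19 (via its dilithium salt 21). Ketone 19 comes from 2',4',6'-trihydroxyacetophenone 18 by double benzylation. Unit 1 is cut before unit 2 because its C2 carbon can travel as a carboxyl group, a spectator that survives the strong base of the key step. An aldehyde or a methyl ketone in that position would not survive. The forward reactions are C-aroylation of a ketone enolate and an acid-catalysed cyclodehydration, both with a single possible ring size.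

**17 from 14 and 15.** Ring C of unit 2 is opened at O1–C2, giving chalcone 16, and at C2–C3 (aldol), giving acetophenone 14 and 4-methoxybenzaldehyde 15, which brings the only methyl ether. The chalcone route is preferred to a second aroylation because it needs no acylation of a phenol. The one free hydroxyl of 14 then decides by itself that the pyranone closes next to the biaryl bond. The aqueous base of the aldol step is also used to saponify the spectator ester.

**14 from 11.** Two benzyl ethers and the C4a–C4 bond (the acetyl group) are removed, passing through acetophenone 13 and its ketiminium salt 12. In 11 the two free ring positions are equivalent, so acetylation raises no regiochemical question. The C8-versus-C6 choice is moved to the benzylation of 13, which must leave free only the hydroxyl wedged between acetyl and aryl.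

**11 from 9 (key disconnection).** The C8–C7 bond of unit 2 is cut, which is the C6–C1 bond of the chain, opening ring A to methyl 6-aryl-3,5-dioxohexanoate 9 (via trione 10). The neighbouring cut, the biaryl bond itself, would require cross-coupling of two partners with three ortho oxygens. That coupling is kept in reserve only. The precursor 9 has one ring fewer and no aryl–aryl bond. The forward reaction must be acylation at carbon, not at oxygen.

**9 from 5 and 6.** The chain is cut at C4–C5 into arylacetic acid 5 (activated as imidazolide 7) and methyl acetoacetate 6 (as dianion 8). This is the standard assembly of 3,5-dioxo esters and uses the cheapest four-carbon unit.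

**5 from 1 and 3.** The aryl–CH2 bond is cut: acid 5 comes from tert-butyl ester 4, made from aryl bromide 2 and the zinc enolate 3. Bromide 2 is the benzyl ether of methyl 3-bromo-4-hydroxybenzoate 1. This takes three steps. The sequence of O-allylation, Claisen rearrangement, benzylation and two-stage oxidative cleavage would take five. The two esters of 4 are chosen so that one can be removed by acid while the other stays.

## Roads not taken

**Alternative 1:** The cut removes ring B of unit 1 (bonds C3'–C4' and C1'–C2'), leaving the 8-ethynylflavone A1 and the 3-hydroxy-2-pyranone A2.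
- Forward step: a [4+2] cycloaddition across C3 and C6 of A2, then loss of CO2, would give hydroxy ester A3.
- Merits: the biaryl bond is never made by coupling, and unit 2 is built first from simple materials. A3 is the free-phenol methyl ester counterpart of 17, so the endgame would be the same. It could reach that stage in fewer steps and without a polyketo ester, which is a real advantage.
- Weak points: 3-hydroxy-2-pyranones add readily to electron-poor dienophiles. A1 is an unactivated, electron-rich aryl alkyne flanked by O7 and O1, so forcing thermal conditions would be needed. The hydroxyl-bearing C3 of A2 must bond to the internal alkyne carbon, which is the more congested orientation, and nothing enforces it. Making A1 also needs a selective functionalisation of C8 over C6.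
- Against it the chosen plan sets: in the Claisen folding the position of the aryl group between two oxygens is fixed by connectivity and not by an orientation preference.

**Alternative 2:** The cut is C2–C3 of both units at once: bis-diketone A5 would arise from biaryl diester A4 by two Baker–Venkataraman acyl shifts.
- Merits: both heterocycles come from one reaction type, and no oxidation step is needed. In those respects it is as good as the endgame chosen here.
- Weak points: A4 already contains the biaryl bond and the ring A acetyl group, so it is an endgame and not an answer to the central problem. It requires aroylation of the most hindered, chelated phenol (between acetyl and aryl) and presupposes the same hydroxyl differentiation as 14. The two acyl shifts differ in steric demand, so mono-shifted and cleaved material is likely. Counted from a 14-type intermediate it is not shorter than steps 8, 9, 11 and 12.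
- Against it the chosen plan sets: the hindered phenol is never acylated and is used only as the internal nucleophile of the ring closure.

**Alternative 3:** The cut is C4a–C4, C4–C3 and O1–C2 of unit 1: iodophenol A6, CO and alkyne A7 would be joined under palladium catalysis to A8, which is identical with 23.
- Merits: it is the most convergent of the four plans. Three bonds form in one operation and the product is one step from 24. In convergence it is better than the linear endgame chosen here.
- Weak points: the alkynone formed after carbonylative coupling can close in the 6-endo mode (flavone) or the 5-exo mode (aurone). A6 is electron-rich with iodine between two oxygens, so oxidative addition and CO insertion are slow, and direct coupling without CO competes. A7 needs the biaryl bond and, in addition, an ethynyl group in place of the carboxyl carbon. That is a change of oxidation state which is awkward once a pyranone is present.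
- Against it the chosen plan sets: ring closures whose size is unambiguous (steps 9 and 12) and a spectator carboxyl group that needs no redox adjustment.

Key step: step 5

Assumption: the C3'–C8 axis of 24 is treated as stereochemically undefined, as drawn, and zinc reagent 3 is used as the commercially supplied ether solution.

## Route

Step 1
Reactants: 1 methyl 3-bromo-4-hydroxybenzoate
Product: 2 methyl 4-(benzyloxy)-3-bromobenzoate
Conditions: BnBr, K2CO3, DMF, 25 °C
Reagents that add atoms: benzyl bromide, BrCc1ccccc1
Why: Williamson ether synthesis on an acidic phenol (para to the ester); the benzyl group then protects O4' of unit 1 to the end of the route.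

Step 2
Reactants: 2 methyl 4-(benzyloxy)-3-bromobenzoate; 3 (2-tert-butoxy-2-oxoethyl)zinc chloride
Product: 4 methyl 4-(benzyloxy)-3-(2-tert-butoxy-2-oxoethyl)benzoate
Conditions: Pd(dba)2 (cat.), P(t-Bu)3 (cat.), THF, 25 to 50 °C
Reagents that add atoms: none
Why: Negishi-type cross-coupling of an aryl bromide with a Reformatsky zinc enolate is established and tolerates the methyl ester; the bulky electron-rich phosphine lets zerovalent palladium insert next to the ortho ether.

Step 3
Reactants: 4 methyl 4-(benzyloxy)-3-(2-tert-butoxy-2-oxoethyl)benzoate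
Product: 5 2-[2-(benzyloxy)-5-(methoxycarbonyl)phenyl]acetic acid
Conditions: CF3CO2H, CH2Cl2, 25 °C
Reagents that add atoms: none
Why: Acidolysis of the tert-butyl ester with loss of isobutene; the methyl ester and the aryl benzyl ether on the electron-poor ring should be stable to trifluoroacetic acid at room temperature.

Step 4
Reactants: 5 2-[2-(benzyloxy)-5-(methoxycarbonyl)phenyl]acetic acid; 6 methyl acetoacetate
Product: 9 methyl 6-[2-(benzyloxy)-5-(methoxycarbonyl)phenyl]-3,5-dioxohexanoate, via acyl imidazolide 7 (not isolated), via dilithium dianion of methyl acetoacetate 8 (not isolated)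
Conditions: 5, CDI, THF, 25 °C; 6, LiN(i-Pr)2 (LDA, 2.1 equiv per 6), THF, −78 to 0 °C; 7 added to 8 (3.5 equiv) at −78 °C, then to −20 °C; cold aq. HCl to pH 4
Reagents that add atoms: none
Why: γ-Acylation of the acetoacetate dianion by an acyl imidazole is the standard route to 3,5-dioxo esters; the excess of 8 covers the imidazole N–H and the acidic product, and the cold, weakly acidic quench should keep 9 from lactonising.

Step 5
Reactants: 9 methyl 6-[2-(benzyloxy)-5-(methoxycarbonyl)phenyl]-3,5-dioxohexanoate
Product: 11 methyl 4-(benzyloxy)-3-(2,4,6-trihydroxyphenyl)benzoate, via 2-arylcyclohexane-1,3,5-trione 10 (not isolated)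
Conditions: KOtBu (2.5 equiv), THF, argon, 0 to 50 °C; then cold degassed aq. HCl
Reagents that add atoms: none
Why: Two equivalents of tert-butoxide should turn 9 into its C2,C4-dianion, so that no monoanion with a free ester and a nucleophilic C5 oxygen, the species that lactonises to a 4-hydroxy-2-pyranone, remains. Proton exchange through tert-butanol should give a small share of the C4,C6-dianion, in which the benzylic C6 carbanion, stabilised by the C5 carbonyl and the aryl ring, is the most nucleophilic centre and the C1 ester is not enolised. C6 attacks C1 and methoxide leaves, a Dieckmann-type Claisen closure in the 6-(enolendo)-exo-trig mode that forms the future C8–C7 bond of unit 2 and gives trione 10. Trione 10 is deprotonated at once and aromatises to the phenolate of 11, which makes the closure irreversible. The closest known reactions are the Claisen cyclisation of β-polyketo esters to phloroglucinols and the KOtBu-mediated closure of 6-aryl-5-oxohexanoates to 2-arylcyclohexane-1,3-diones. Every other carbanion–carbonyl pairing in 9 would give a four-membered ring, and the aryl methyl ester is remote and not activated. No stereocentre is formed. The selectivity needed is C- over O-acylation; it is secured by an excess of a non-nucleophilic base in an aprotic medium, which puts the charge on carbon, by the weakly chelating potassium ion, which lets the C4–C5 bond take the geometry that brings C6 to C1, and by the aromatisation.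

Step 6
Reactants: 11 methyl 4-(benzyloxy)-3-(2,4,6-trihydroxyphenyl)benzoate
Product: 13 methyl 3-(3-acetyl-2,4,6-trihydroxyphenyl)-4-(benzyloxy)benzoate, via ketiminium chloride 12 (not isolated)
Conditions: MeCN, ZnCl2, HCl (gas), Et2O, 0 °C; then H2O, 90 °C
Reagents that add atoms: acetonitrile, CC#N; water, O
Why: Houben–Hoesch acylation, the classical C-acetylation of phloroglucinols; the two free ring positions of 11 are equivalent, and the iminium salt 12 deactivates the ring against a second acylation before it is hydrolysed to the ketone.

Step 7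
Reactants: 13 methyl 3-(3-acetyl-2,4,6-trihydroxyphenyl)-4-(benzyloxy)benzoate
Product: 14 methyl 3-[3-acetyl-4,6-bis(benzyloxy)-2-hydroxyphenyl]-4-(benzyloxy)benzoate
Conditions: BnBr (2.1 equiv), K2CO3, DMF, 25 °C
Reagents that add atoms: benzyl bromide, BrCc1ccccc1
Why: Williamson etherification; the hydroxyl para to the acetyl group (most acidic, not hydrogen-bonded) should react first and then the ortho hydroxyl that has only hydrogen on its other side. The hydroxyl left free is chelated to the carbonyl and buried between acetyl and aryl, and it is this choice that later places the aryl group at C8 and not at C6.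

Step 8
Reactants: 14 methyl 3-[3-acetyl-4,6-bis(benzyloxy)-2-hydroxyphenyl]-4-(benzyloxy)benzoate; 15 4-methoxybenzaldehyde
Product: 16 4-(benzyloxy)-3-{4,6-bis(benzyloxy)-2-hydroxy-3-[(2E)-3-(4-methoxyphenyl)prop-2-enoyl]phenyl}benzoic acid
Conditions: KOH (excess), EtOH–THF–H2O, 25 to 50 °C; then aq. HCl
Reagents that add atoms: potassium hydroxide, [K+].[OH-]
Why: Claisen–Schmidt condensation of a 2-hydroxyacetophenone with a non-enolisable aldehyde gives the E-enone by elimination from the aldol; the same aqueous hydroxide is meant to saponify the aryl methyl ester, which frees the carboxyl group needed in step 11.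

Step 9
Reactants: 16 4-(benzyloxy)-3-{4,6-bis(benzyloxy)-2-hydroxy-3-[(2E)-3-(4-methoxyphenyl)prop-2-enoyl]phenyl}benzoic acid
Product: 17 4-(benzyloxy)-3-[5,7-bis(benzyloxy)-2-(4-methoxyphenyl)-4-oxo-4H-chromen-8-yl]benzoic acid
Conditions: I2 (cat.), DMSO, 130 °C
Reagents that add atoms: none
Why: Iodine-catalysed oxidative cyclisation of a 2'-hydroxychalcone (oxa-Michael addition, α-iodination, loss of HI, with DMSO reoxidising HI); only one phenol is free, so O1–C2 of unit 2 can close only onto the oxygen next to the biaryl bond.

Step 10
Reactants: 18 1-(2,4,6-trihydroxyphenyl)ethan-1-one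
Product: 19 1-[2,4-bis(benzyloxy)-6-hydroxyphenyl]ethan-1-one
Conditions: BnBr (2.0 equiv), K2CO3, DMF, 25 °C
Reagents that add atoms: benzyl bromide, BrCc1ccccc1
Why: Williamson etherification; the two ortho hydroxyls are equivalent and the one that remains is held by the hydrogen bond to the carbonyl group, a standard preparation of this ring A building block.

Step 11
Reactants: 17 4-(benzyloxy)-3-[5,7-bis(benzyloxy)-2-(4-methoxyphenyl)-4-oxo-4H-chromen-8-yl]benzoic acid; 19 1-[2,4-bis(benzyloxy)-6-hydroxyphenyl]ethan-1-one
Product: 22 1-[2,4-bis(benzyloxy)-6-hydroxyphenyl]-3-{4-(benzyloxy)-3-[5,7-bis(benzyloxy)-2-(4-methoxyphenyl)-4-oxo-4H-chromen-8-yl]phenyl}propane-1,3-dione, via acid chloride 20 (not isolated), via dilithium phenoxide enolate 21 (not isolated)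
Conditions: 17, (COCl)2, DMF (cat.), CH2Cl2, 0 to 25 °C, evaporate; 19, LiN(SiMe3)2 (3 equiv), THF, −78 to −10 °C; 20 added at −78 °C, then to 25 °C; aq. HCl
Reagents that add atoms: none
Why: C-Aroylation of the lithium enolate of a 2-hydroxyacetophenone with an aroyl chloride gives the Baker–Venkataraman diketone directly; the third equivalent of base holds the product as its enolate and stops a second acylation, and at −78 °C the acid chloride should be far more electrophilic than the pyranone of unit 2.

Step 12
Reactants: 22 1-[2,4-bis(benzyloxy)-6-hydroxyphenyl]-3-{4-(benzyloxy)-3-[5,7-bis(benzyloxy)-2-(4-methoxyphenyl)-4-oxo-4H-chromen-8-yl]phenyl}propane-1,3-dione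
Product: 23 5,7-bis(benzyloxy)-8-{2-(benzyloxy)-5-[5,7-bis(benzyloxy)-4-oxo-4H-chromen-2-yl]phenyl}-2-(4-methoxyphenyl)-4H-chromen-4-one
Conditions: H2SO4 (cat.), AcOH, 60 °C
Reagents that add atoms: none
Why: Acid-catalysed cyclodehydration of a 2-hydroxyaryl 1,3-diketone (hemiketal formation, then loss of water) closes ring C of unit 1; only a six-membered ring can form, and with O5 of unit 2 still benzylated no C8-to-C6 isomerisation is open.

Step 13
Reactants: 23 5,7-bis(benzyloxy)-8-{2-(benzyloxy)-5-[5,7-bis(benzyloxy)-4-oxo-4H-chromen-2-yl]phenyl}-2-(4-methoxyphenyl)-4H-chromen-4-one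
Product: 24 podocarpusflavone A
Conditions: H2 (1 atm), Pd/C, THF–MeOH, 25 °C
Reagents that add atoms: none
Why: Hydrogenolysis of five aryl benzyl ethers; the aryl methyl ether is inert, and the neutral conditions at ambient pressure should spare the pyranone double bonds and avoid acid-induced migration of the aryl group.

## Compound list

1 | methyl 3-bromo-4-hydroxybenzoate | COC(=O)c1ccc(O)c(Br)c1 | starting material
2 | methyl 4-(benzyloxy)-3-bromobenzoate | COC(=O)c1ccc(OCc2ccccc2)c(Br)c1 | intermediate
3 | (2-tert-butoxy-2-oxoethyl)zinc chloride | CC(C)(C)OC(=O)C[Zn]Cl | starting material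
4 | methyl 4-(benzyloxy)-3-(2-tert-butoxy-2-oxoethyl)benzoate | COC(=O)c1ccc(OCc2ccccc2)c(CC(=O)OC(C)(C)C)c1 | intermediate
5 | 2-[2-(benzyloxy)-5-(methoxycarbonyl)phenyl]acetic acid | COC(=O)c1ccc(OCc2ccccc2)c(CC(=O)O)c1 | intermediate
6 | methyl acetoacetate | COC(=O)CC(C)=O | starting material
7 | methyl 4-(benzyloxy)-3-[2-(1H-imidazol-1-yl)-2-oxoethyl]benzoate (acyl imidazolide) | COC(=O)c1ccc(OCc2ccccc2)c(CC(=O)n2ccnc2)c1 | intermediate
8 | dilithium dianion of methyl acetoacetate | [Li+].[Li+].C=C([O-])C=C([O-])OC | intermediate
9 | methyl 6-[2-(benzyloxy)-5-(methoxycarbonyl)phenyl]-3,5-dioxohexanoate | COC(=O)CC(=O)CC(=O)Cc1cc(C(=O)OC)ccc1OCc1ccccc1 | intermediate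
10 | methyl 4-(benzyloxy)-3-(2,4,6-trioxocyclohexyl)benzoate | COC(=O)c1ccc(OCc2ccccc2)c(C2C(=O)CC(=O)CC2=O)c1 | intermediate
11 | methyl 4-(benzyloxy)-3-(2,4,6-trihydroxyphenyl)benzoate | COC(=O)c1ccc(OCc2ccccc2)c(-c2c(O)cc(O)cc2O)c1 | intermediate
12 | 1-{3-[2-(benzyloxy)-5-(methoxycarbonyl)phenyl]-2,4,6-trihydroxyphenyl}ethan-1-iminium chloride | COC(=O)c1ccc(OCc2ccccc2)c(-c2c(O)cc(O)c(C(C)=[NH2+])c2O)c1.[Cl-] | intermediate
13 | methyl 3-(3-acetyl-2,4,6-trihydroxyphenyl)-4-(benzyloxy)benzoate | COC(=O)c1ccc(OCc2ccccc2)c(-c2c(O)cc(O)c(C(C)=O)c2O)c1 | intermediate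
14 | methyl 3-[3-acetyl-4,6-bis(benzyloxy)-2-hydroxyphenyl]-4-(benzyloxy)benzoate | COC(=O)c1ccc(OCc2ccccc2)c(-c2c(OCc3ccccc3)cc(OCc3ccccc3)c(C(C)=O)c2O)c1 | intermediate
15 | 4-methoxybenzaldehyde | COc1ccc(C=O)cc1 | starting material
16 | 4-(benzyloxy)-3-{4,6-bis(benzyloxy)-2-hydroxy-3-[(2E)-3-(4-methoxyphenyl)prop-2-enoyl]phenyl}benzoic acid | COc1ccc(/C=C/C(=O)c2c(OCc3ccccc3)cc(OCc3ccccc3)c(-c3cc(C(=O)O)ccc3OCc3ccccc3)c2O)cc1 | intermediate
17 | 4-(benzyloxy)-3-[5,7-bis(benzyloxy)-2-(4-methoxyphenyl)-4-oxo-4H-chromen-8-yl]benzoic acid | COc1ccc(-c2cc(=O)c3c(OCc4ccccc4)cc(OCc4ccccc4)c(-c4cc(C(=O)O)ccc4OCc4ccccc4)c3o2)cc1 | intermediate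
18 | 1-(2,4,6-trihydroxyphenyl)ethan-1-one | CC(=O)c1c(O)cc(O)cc1O | starting material
19 | 1-[2,4-bis(benzyloxy)-6-hydroxyphenyl]ethan-1-one | CC(=O)c1c(O)cc(OCc2ccccc2)cc1OCc1ccccc1 | intermediate
20 | 4-(benzyloxy)-3-[5,7-bis(benzyloxy)-2-(4-methoxyphenyl)-4-oxo-4H-chromen-8-yl]benzoyl chloride | COc1ccc(-c2cc(=O)c3c(OCc4ccccc4)cc(OCc4ccccc4)c(-c4cc(C(=O)Cl)ccc4OCc4ccccc4)c3o2)cc1 | intermediate
21 | dilithium 3,5-bis(benzyloxy)-2-(1-oxidoethenyl)phenolate | [Li+].[Li+].C=C([O-])c1c([O-])cc(OCc2ccccc2)cc1OCc1ccccc1 | intermediate
22 | 1-[2,4-bis(benzyloxy)-6-hydroxyphenyl]-3-{4-(benzyloxy)-3-[5,7-bis(benzyloxy)-2-(4-methoxyphenyl)-4-oxo-4H-chromen-8-yl]phenyl}propane-1,3-dione | COc1ccc(-c2cc(=O)c3c(OCc4ccccc4)cc(OCc4ccccc4)c(-c4cc(C(=O)CC(=O)c5c(O)cc(OCc6ccccc6)cc5OCc5ccccc5)ccc4OCc4ccccc4)c3o2)cc1 | intermediate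
23 | 5,7-bis(benzyloxy)-8-{2-(benzyloxy)-5-[5,7-bis(benzyloxy)-4-oxo-4H-chromen-2-yl]phenyl}-2-(4-methoxyphenyl)-4H-chromen-4-one | COc1ccc(-c2cc(=O)c3c(OCc4ccccc4)cc(OCc4ccccc4)c(-c4cc(-c5cc(=O)c6c(OCc7ccccc7)cc(OCc7ccccc7)cc6o5)ccc4OCc4ccccc4)c3o2)cc1 | intermediate
24 | podocarpusflavone A, 8-[5-(5,7-dihydroxy-4-oxo-4H-chromen-2-yl)-2-hydroxyphenyl]-5,7-dihydroxy-2-(4-methoxyphenyl)-4H-chromen-4-one | COc1ccc(-c2cc(=O)c3c(O)cc(O)c(-c4cc(-c5cc(=O)c6c(O)cc(O)cc6o5)ccc4O)c3o2)cc1 | target

## Step count and risks

Total: 13 steps. Longest linear sequence: 12 steps (1 to 24 through steps 1–9 and 11–13); step 10 is a one-step side branch.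

**Step 5 (key step).**
- What may go wrong: acylation at oxygen instead of carbon, that is, lactonisation through the C5 enolate oxygen. It would take over if the monoanion builds up or if proton exchange to the C4,C6-dianion is too slow. The substrate could also rest as an unreactive polyanion, or the chain could be cut by retro-Claisen attack of the released methoxide. The aryl group activates C6 less than the second carbonyl group does in the polyketo esters for which this closure is best known.
- Fallback: the 2-arylphloroglucinol is made by cross-coupling, setting out from bromide 2 and returning at 11. The tris(methoxymethyl) ether of phloroglucinol, 1,3,5-tris(methoxymethoxy)benzene F1, is lithiated between two ether groups (n-BuLi) and quenched with B(OMe)3 to give [2,4,6-tris(methoxymethoxy)phenyl]boronic acid F2. Suzuki–Miyaura coupling of F2 with 2 (Pd(OAc)2, SPhos, K3PO4) should give methyl 4-(benzyloxy)-3-[2,4,6-tris(methoxymethoxy)phenyl]benzoate F3. Its three acetal groups are removed with HCl in methanol to give 11.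

**Step 4.**
- What may go wrong: proton transfer from the benzylic position of the acyl imidazole to the strongly basic dianion, so that enolisation replaces acylation, and lactonisation of the product during acidic work-up.
- Fallback: a neutral γ-acylation, setting out from acid 5 and returning at 9. Acid 5 is converted with oxalyl chloride into methyl 4-(benzyloxy)-3-(2-chloro-2-oxoethyl)benzoate F4. F4 is combined in CH2Cl2 at −78 to 20 °C with the bis(silyl) dienol ether of 6, 1-methoxy-1,3-bis(trimethylsilyloxy)buta-1,3-diene F5, which reacts at its terminal carbon. Mild aqueous work-up then gives 9 without any strong base.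

**Step 7.**
- What may go wrong: loss of site selectivity between the two ortho hydroxyls (both can chelate the carbonyl group), over-benzylation, and some C-benzylation at the last free ring position. An error here would lead to the C6-linked isomer.
- Fallback: protect everything and then remove one group selectively, setting out from 13 and returning at 14. Exhaustive benzylation (excess BnBr, K2CO3, DMF, 70 °C) gives methyl 3-[3-acetyl-2,4,6-tris(benzyloxy)phenyl]-4-(benzyloxy)benzoate F6. MgBr2·OEt2 in toluene–ether cleaves only benzyl ethers ortho to the carbonyl group. Of the two, the one wedged between acetyl and aryl is twisted out of the ring plane and more strained, and it is expected to go first, giving 14.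

**Step 11.**
- What may go wrong: acylation at the phenoxide oxygen without subsequent acyl shift, double acylation, or attack of the enolate on the pyranone of unit 2.
- Fallback: the two-stage Baker–Venkataraman sequence, setting out from 17 and 19 and returning at 22. Carbodiimide esterification (EDC·HCl, DMAP) gives 2-acetyl-3,5-bis(benzyloxy)phenyl 4-(benzyloxy)-3-[5,7-bis(benzyloxy)-2-(4-methoxyphenyl)-4-oxo-4H-chromen-8-yl]benzoate F7, which rearranges to 22 with KOtBu in THF.

## Further compounds

F1 | step 5 | 1,3,5-tris(methoxymethoxy)benzene | COCOc1cc(OCOC)cc(OCOC)c1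
F2 | step 5 | [2,4,6-tris(methoxymethoxy)phenyl]boronic acid | COCOc1cc(OCOC)c(B(O)O)c(OCOC)c1
F3 | step 5 | methyl 4-(benzyloxy)-3-[2,4,6-tris(methoxymethoxy)phenyl]benzoate | COC(=O)c1ccc(OCc2ccccc2)c(-c2c(OCOC)cc(OCOC)cc2OCOC)c1
F4 | step 4 | methyl 4-(benzyloxy)-3-(2-chloro-2-oxoethyl)benzoate | COC(=O)c1ccc(OCc2ccccc2)c(CC(=O)Cl)c1
F5 | step 4 | 1-methoxy-1,3-bis(trimethylsilyloxy)buta-1,3-diene | COC(O[Si](C)(C)C)=CC(=C)O[Si](C)(C)C
F6 | step 7 | methyl 3-[3-acetyl-2,4,6-tris(benzyloxy)phenyl]-4-(benzyloxy)benzoate | COC(=O)c1ccc(OCc2ccccc2)c(-c2c(OCc3ccccc3)cc(OCc3ccccc3)c(C(C)=O)c2OCc2ccccc2)c1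
F7 | step 11 | 2-acetyl-3,5-bis(benzyloxy)phenyl 4-(benzyloxy)-3-[5,7-bis(benzyloxy)-2-(4-methoxyphenyl)-4-oxo-4H-chromen-8-yl]benzoate | COc1ccc(-c2cc(=O)c3c(OCc4ccccc4)cc(OCc4ccccc4)c(-c4cc(C(=O)Oc5cc(OCc6ccccc6)cc(OCc6ccccc6)c5C(C)=O)ccc4OCc4ccccc4)c3o2)cc1
A1 | alternative 1 | 5,7-bis(benzyloxy)-8-ethynyl-2-(4-methoxyphenyl)-4H-chromen-4-one | COc1ccc(-c2cc(=O)c3c(OCc4ccccc4)cc(OCc4ccccc4)c(C#C)c3o2)cc1
A2 | alternative 1 | methyl 3-hydroxy-2-oxo-2H-pyran-6-carboxylate | COC(=O)c1ccc(O)c(=O)o1
A3 | alternative 1 | methyl 3-[5,7-bis(benzyloxy)-2-(4-methoxyphenyl)-4-oxo-4H-chromen-8-yl]-4-hydroxybenzoate | COc1ccc(-c2cc(=O)c3c(OCc4ccccc4)cc(OCc4ccccc4)c(-c4cc(C(=O)OC)ccc4O)c3o2)cc1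
A4 | alternative 2 | 2-acetyl-3,5-bis(benzyloxy)phenyl 3-{3-acetyl-4,6-bis(benzyloxy)-2-[(4-methoxybenzoyl)oxy]phenyl}-4-(benzyloxy)benzoate | COc1ccc(C(=O)Oc2c(C(C)=O)c(OCc3ccccc3)cc(OCc3ccccc3)c2-c2cc(C(=O)Oc3cc(OCc4ccccc4)cc(OCc4ccccc4)c3C(C)=O)ccc2OCc2ccccc2)cc1
A5 | alternative 2 | 1-[2,4-bis(benzyloxy)-6-hydroxyphenyl]-3-{4-(benzyloxy)-3-[4,6-bis(benzyloxy)-2-hydroxy-3-[3-(4-methoxyphenyl)-3-oxopropanoyl]phenyl]phenyl}propane-1,3-dione | COc1ccc(C(=O)CC(=O)c2c(O)c(-c3cc(C(=O)CC(=O)c4c(O)cc(OCc5ccccc5)cc4OCc4ccccc4)ccc3OCc3ccccc3)c(OCc3ccccc3)cc2OCc2ccccc2)cc1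
A6 | alternative 3 | 3,5-bis(benzyloxy)-2-iodophenol | Oc1cc(OCc2ccccc2)cc(OCc2ccccc2)c1I
A7 | alternative 3 | 5,7-bis(benzyloxy)-8-[2-(benzyloxy)-5-ethynylphenyl]-2-(4-methoxyphenyl)-4H-chromen-4-one | COc1ccc(-c2cc(=O)c3c(OCc4ccccc4)cc(OCc4ccccc4)c(-c4cc(C#C)ccc4OCc4ccccc4)c3o2)cc1
A8 | alternative 3 | 5,7-bis(benzyloxy)-8-{2-(benzyloxy)-5-[5,7-bis(benzyloxy)-4-oxo-4H-chromen-2-yl]phenyl}-2-(4-methoxyphenyl)-4H-chromen-4-one | COc1ccc(-c2cc(=O)c3c(OCc4ccccc4)cc(OCc4ccccc4)c(-c4cc(-c5cc(=O)c6c(OCc7ccccc7)cc(OCc7ccccc7)cc6o5)ccc4OCc4ccccc4)c3o2)cc1
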